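## Retrosynthetic overview

1. Enabling feature: in the pyranone ring, C2 is bonded to ring oxygen O1 and to benzofuran C5, which is para to the furan oxygen. C2 can therefore carry a doubly stabilised oxocarbenium ion, while its neighbour C3 is the α-carbon of the C4 aryl ketone, a latent enolate.
2. Key disconnection C2–C3: the chroman-4-one is the [1,3] O-to-C isomer of a racemic 2-aryl-4-methylidene-4H-1,3-benzodioxine. An enantioconvergent Petasis–Ferrier-type rearrangement under chiral-anion control closes the pyranone ring and sets C2.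
3. The enol acetal comes from Petasis methylenation of a benzodioxin-4-one. That lactone is made by silyl-acetal union of 2,4,6-trihydroxybenzoic acid (two equivalent ortho OH groups, so no regiochemical issue) with 7-prenylbenzofuran-5-carbaldehyde.
4. The aldehyde comes from 3-bromo-4-hydroxybenzaldehyde by iodination, Sonogashira/5-endo-dig furan closure, desilylation and Stille prenylation.
5. Ring order: furan ring, then the temporary 1,3-dioxinone ring, then the pyranone ring (the dioxine ring is consumed). Both benzene rings are purchased.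

Key step: step 8

Assumption: the sense of induction of the chiral anion in step 8 cannot be derived from a model for this new substrate class. The catalyst enantiomer that exposes the Si face of the cation is chosen by a trial run.

## Route

Step 1
Reactants: 1 3-bromo-4-hydroxybenzaldehyde
Product: 2 3-bromo-4-hydroxy-5-iodobenzaldehyde
Conditions: NIS (1.05 equiv), p-TsOH (10 mol %), MeCN, 0 °C to rt
Reagents that add atoms: N-iodosuccinimide, O=C1CCC(=O)N1I
Why: Electrophilic aromatic iodination, in which the phenol OH directs the iodonium equivalent to its only free ortho position (para is blocked by CHO, the other ortho position by Br), so a single regioisomer is expected.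

Step 2
Reactants: 2 3-bromo-4-hydroxy-5-iodobenzaldehyde
Product: 4 7-bromo-2-(trimethylsilyl)-1-benzofuran-5-carbaldehyde, via o-alkynylphenol 3 (not isolated)
Conditions: Me3SiC≡CH (1.2 equiv), PdCl2(PPh3)2 (2 mol %), CuI (4 mol %), Et3N, DMF, rt, then 65 °C
Reagents that add atoms: ethynyltrimethylsilane, C#C[Si](C)(C)C
Why: Sonogashira coupling takes place selectively at the weaker C–I bond at room temperature, and on warming the o-alkynylphenol 3 closes the furan ring by Cu/amine-promoted 5-endo-dig cycloisomerisation, the C–Br bond being kept for step 4.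

Step 3
Reactants: 4 7-bromo-2-(trimethylsilyl)-1-benzofuran-5-carbaldehyde
Product: 5 7-bromo-1-benzofuran-5-carbaldehyde
Conditions: TBAF (1.1 equiv), wet THF, 0 °C
Reagents that add atoms: none
Why: Fluoride-induced protodesilylation of a 2-silylbenzofuran, driven by Si–F bond formation and the relatively stabilised C2 heteroaryl anion, leaves the aldehyde and the aryl bromide untouched.

Step 4
Reactants: 5 7-bromo-1-benzofuran-5-carbaldehyde
Product: 6 7-(3-methylbut-2-en-1-yl)-1-benzofuran-5-carbaldehyde
Conditions: Bu3SnCH2CH=CMe2 (1.2 equiv), Pd(PPh3)4 (5 mol %), DMF, 90 °C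
Reagents that add atoms: tributyl(3-methylbut-2-en-1-yl)stannane, CCCC[Sn](CCCC)(CCCC)CC=C(C)C
Why: Migita–Kosugi–Stille coupling, in which oxidative addition into the C7–Br bond, transfer of the prenyl group from tin and reductive elimination at the unsubstituted allyl terminus should give the linear prenyl arene under neutral conditions that tolerate the free aldehyde.

Step 5
Reactants: 7 2,4,6-trihydroxybenzoic acid (dried), 6 7-(3-methylbut-2-en-1-yl)-1-benzofuran-5-carbaldehyde
Product: 10 rac-5,7-dihydroxy-2-[7-(3-methylbut-2-en-1-yl)-1-benzofuran-5-yl]-4H-1,3-benzodioxin-4-one, via tetrakis(trimethylsilyl) derivative 8 (not isolated), via bis(trimethylsilyl) benzodioxinone 9 (not isolated)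
Conditions: (i) HMDS (2.5 equiv), THF, rt, then evaporation; (ii) 6, TMSOTf (10 mol %), CH2Cl2, −78 °C, then pyridine; (iii) MeOH, citric acid (cat.), 0 °C
Reagents that add atoms: none
Why: TMSOTf-catalysed silyl acetalisation (Noyori-type conditions, the union stage of the Petasis–Ferrier tactic), in which the silyl ester and one of the two equivalent ortho silyl ethers of 8 condense with the aldehyde, driven by loss of hexamethyldisiloxane, at a temperature at which the prenyl group and the furan survive; the acetal centre forms racemic, which is harmless because step 8 erases it.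

Step 6
Reactants: 10 rac-5,7-dihydroxy-2-[7-(3-methylbut-2-en-1-yl)-1-benzofuran-5-yl]-4H-1,3-benzodioxin-4-one
Product: 11 rac-5,7-bis[(tert-butyldimethylsilyl)oxy]-2-[7-(3-methylbut-2-en-1-yl)-1-benzofuran-5-yl]-4H-1,3-benzodioxin-4-one
Conditions: TBSCl (2.6 equiv), imidazole (5 equiv), DMAP (5 mol %), DMF, rt
Reagents that add atoms: tert-butyldimethylsilyl chloride, CC(C)(C)[Si](C)(C)Cl
Why: Standard imidazole-mediated silylation of both phenols gives fluoride-labile, non-acetal protecting groups that tolerate the titanium carbene of step 7 and the silylium catalyst of step 8.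

Step 7
Reactants: 11 rac-5,7-bis[(tert-butyldimethylsilyl)oxy]-2-[7-(3-methylbut-2-en-1-yl)-1-benzofuran-5-yl]-4H-1,3-benzodioxin-4-one
Product: 12 rac-5,7-bis[(tert-butyldimethylsilyl)oxy]-4-methylidene-2-[7-(3-methylbut-2-en-1-yl)-1-benzofuran-5-yl]-4H-1,3-benzodioxine
Conditions: Cp2TiMe2 (2.5 equiv), toluene, 70 °C, dark; filtration through basic alumina (1 % Et3N)
Reagents that add atoms: dimethyltitanocene, C[Ti](C)(C1C=CC=C1)C1C=CC=C1
Why: Petasis methylenation, in which thermally generated Cp2Ti=CH2 adds to the lactone carbonyl by [2+2] cycloaddition and cycloreverts to the exocyclic enol ether, as in the methylenation of 1,3-dioxan-4-ones, under non-acidic and non-basic conditions that leave the acetal, the trisubstituted alkene, the furan and the silyl ethers intact.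

Step 8
Reactants: 12 rac-5,7-bis[(tert-butyldimethylsilyl)oxy]-4-methylidene-2-[7-(3-methylbut-2-en-1-yl)-1-benzofuran-5-yl]-4H-1,3-benzodioxine
Product: 14 (2S)-5,7-bis[(tert-butyldimethylsilyl)oxy]-2-[7-(3-methylbut-2-en-1-yl)-1-benzofuran-5-yl]-2,3-dihydro-4H-chromen-4-one, via ring-opened oxocarbenium enol silane 13 (not isolated)
Conditions: IDPi (BINOL-derived imidodiphosphorimidate, 3,3′-diphenyl, N-triflyl core; 5 mol %, enantiomer giving the (2S)-ketone, pre-silylated with allyltrimethylsilane, 6 mol %), toluene (0.02 M), −78 °C; then Et3N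
Reagents that add atoms: none
Why: Proposed new method: the silylated IDPi transfers Me3Si+ to the enol-ether oxygen O3 of 12, the C2–O3 acetal bond ionises because the cation is carried both by ring oxygen O1 and by benzofuran C5 para to the furan oxygen, and the methylidene carbon of the tethered enol silane in 13 then attacks the oxocarbenium carbon and returns the silyl cation to the anion, so that the 1,3-dioxine skeleton becomes the chroman-4-one skeleton by a net [1,3] O-to-C shift. The closest known reaction types are the Me2AlCl-promoted Petasis–Ferrier rearrangement of 4-methylidene-1,3-dioxanes to tetrahydropyran-4-ones, the chiral-phosphoric-acid-catalysed aza-Petasis–Ferrier rearrangement, and the IDPi-catalysed asymmetric Prins cyclisations and Mukaiyama-type additions to oxocarbenium ions; new here are the benzo-fused substrate class and the enantioselective all-oxygen version. The pyranone ring closes in a 6-(enolendo)-endo-trig mode through a half-chair with the benzofuranyl group pseudo-equatorial. The acetal stereocentre of racemic 12 is erased on ionisation, so both enantiomers converge on one achiral cation, and C2 is set solely by the confined chiral anion, which must leave the Si face of the oxocarbenium carbon open to give (S). The step needs C2–O3 rather than C2–O1 cleavage (the latter is reversible and has no C–C outlet), intramolecular rather than intermolecular capture (secured by the ortho tether, high dilution and −78 °C), and no racemic background (the chiral imidate is the only counter-ion and no protic acid remains, which also spares the prenyl alkene, the furan and the aryl silyl ethers).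

Step 9
Reactants: 14 (2S)-5,7-bis[(tert-butyldimethylsilyl)oxy]-2-[7-(3-methylbut-2-en-1-yl)-1-benzofuran-5-yl]-2,3-dihydro-4H-chromen-4-one
Product: 15 abyssinoflavanone VI, (2S)-5,7-dihydroxy-2-[7-(3-methylbut-2-en-1-yl)-1-benzofuran-5-yl]-2,3-dihydro-4H-chromen-4-one
Conditions: Et3N·3HF (3 equiv), THF, 0 °C to rt
Reagents that add atoms: none
Why: Fluoride cleavage of the two aryl silyl ethers in a slightly acidic medium avoids free phenoxide and thus the retro-oxa-Michael opening to the chalcone that would racemise C2, and it does not touch the prenyl group or the furan.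

## Compound list

1 | 3-bromo-4-hydroxybenzaldehyde | O=Cc1ccc(O)c(Br)c1 | starting material
2 | 3-bromo-4-hydroxy-5-iodobenzaldehyde | O=Cc1cc(Br)c(O)c(I)c1 | intermediate
3 | 3-bromo-4-hydroxy-5-[(trimethylsilyl)ethynyl]benzaldehyde (not isolated) | O=Cc1cc(Br)c(O)c(C#C[Si](C)(C)C)c1 | intermediate
4 | 7-bromo-2-(trimethylsilyl)-1-benzofuran-5-carbaldehyde | O=Cc1cc(Br)c2oc([Si](C)(C)C)cc2c1 | intermediate
5 | 7-bromo-1-benzofuran-5-carbaldehyde | O=Cc1cc(Br)c2occc2c1 | intermediate
6 | 7-(3-methylbut-2-en-1-yl)-1-benzofuran-5-carbaldehyde | CC(C)=CCc1cc(C=O)cc2ccoc12 | intermediate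
7 | 2,4,6-trihydroxybenzoic acid | O=C(O)c1c(O)cc(O)cc1O | starting material
8 | trimethylsilyl 2,4,6-tris[(trimethylsilyl)oxy]benzoate (not isolated) | C[Si](C)(C)OC(=O)c1c(O[Si](C)(C)C)cc(O[Si](C)(C)C)cc1O[Si](C)(C)C | intermediate
9 | rac-2-[7-(3-methylbut-2-en-1-yl)-1-benzofuran-5-yl]-5,7-bis[(trimethylsilyl)oxy]-4H-1,3-benzodioxin-4-one (not isolated) | O=C1OC(c2cc(CC=C(C)C)c3occc3c2)Oc2cc(O[Si](C)(C)C)cc(O[Si](C)(C)C)c21 | intermediate
10 | rac-5,7-dihydroxy-2-[7-(3-methylbut-2-en-1-yl)-1-benzofuran-5-yl]-4H-1,3-benzodioxin-4-one | O=C1OC(c2cc(CC=C(C)C)c3occc3c2)Oc2cc(O)cc(O)c21 | intermediate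
11 | rac-5,7-bis[(tert-butyldimethylsilyl)oxy]-2-[7-(3-methylbut-2-en-1-yl)-1-benzofuran-5-yl]-4H-1,3-benzodioxin-4-one | O=C1OC(c2cc(CC=C(C)C)c3occc3c2)Oc2cc(O[Si](C)(C)C(C)(C)C)cc(O[Si](C)(C)C(C)(C)C)c21 | intermediate
12 | rac-5,7-bis[(tert-butyldimethylsilyl)oxy]-4-methylidene-2-[7-(3-methylbut-2-en-1-yl)-1-benzofuran-5-yl]-4H-1,3-benzodioxine | C=C1OC(c2cc(CC=C(C)C)c3occc3c2)Oc2cc(O[Si](C)(C)C(C)(C)C)cc(O[Si](C)(C)C(C)(C)C)c21 | intermediate
13 | ring-opened aryl oxocarbenium ion bearing the ortho trimethylsilyl enol ether (not isolated; counter-ion is the IDPi anion, Me3Si comes from the catalyst) | C=C(O[Si](C)(C)C)c1c(O[Si](C)(C)C(C)(C)C)cc(O[Si](C)(C)C(C)(C)C)cc1[O+]=Cc1cc(CC=C(C)C)c2occc2c1 | intermediate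
14 | (2S)-5,7-bis[(tert-butyldimethylsilyl)oxy]-2-[7-(3-methylbut-2-en-1-yl)-1-benzofuran-5-yl]-2,3-dihydro-4H-chromen-4-one | CC(C)=CCc1cc([C@@H]2CC(=O)c3c(O[Si](C)(C)C(C)(C)C)cc(O[Si](C)(C)C(C)(C)C)cc3O2)cc2ccoc12 | intermediate
15 | abyssinoflavanone VI, (2S)-5,7-dihydroxy-2-[7-(3-methylbut-2-en-1-yl)-1-benzofuran-5-yl]-2,3-dihydro-4H-chromen-4-one | CC(C)=CCc1cc([C@@H]2CC(=O)c3c(O)cc(O)cc3O2)cc2ccoc12 | target

## Step count and risks

Total step count: 9. Longest linear sequence: 9 steps (1 to 15; acid 7 enters at step 5).

**Step 8 (labelled).** The bulky substrate may fit the confined anion poorly, so that facial discrimination is weak. The basic product ketone may also hold back the silyl cation and stall turnover.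

The fallback uses known chemistry and moves stereocontrol from the rearrangement to a resolution. From 12, the classical Petasis–Ferrier rearrangement with Me2AlCl (1.1 equiv, CH2Cl2, −78 °C) closes the same bond and should give the racemic bis-silyl flavanone F1. F1 is then resolved kinetically by Noyori-type asymmetric transfer hydrogenation (RuCl(p-cymene)[(R,R)-TsDPEN], HCO2H/Et3N, EtOAc, rt, stopped near half conversion), an established reaction type for racemic flavanones. This should reduce the (R)-ketone to the cis-(2R,4R)-flavan-4-ol F2 and leave the (S)-ketone, which is 14 and is separated by chromatography. The route is rejoined at 14.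

**Step 7.** The [2+2] addition may be slow at a lactone carbonyl that is electron-rich and flanked by the peri silyloxy group. The very acid-labile aryl enol acetal may also hydrolyse or ionise during isolation.

In the fallback, C3 is brought in with the phloroglucinol ring instead of by methylenation, and the same cation is reached from an acyclic mixed acetal. Commercial 2,4,6-trihydroxyacetophenone is bis-silylated (TBSCl 2 equiv, imidazole, DMF; one chelated ortho OH stays free) to the phenol F3. From 6, HC(OMe)3/PPTS/MeOH gives the dimethyl acetal F4, and AcCl with cat. ZnBr2 in toluene converts it into the α-chloro ether F5. F5 is used at once to alkylate the sodium salt of F3 (NaH, THF/DMF, 0 °C), giving the mixed O-aryl O-methyl acetal F6. LDA then TMSCl (THF, −78 °C) gives the enol silane F7. Under the conditions of step 8 the silyl cation removes the methoxy group, which leads to the same ion 13, and the route is rejoined at 14.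

**Step 5.** The activated aldehyde may attack the electron-rich ring carbons of 8 (Friedel–Crafts alkylation) instead of oxygen. The acid may decarboxylate during silylation, and traces of triflic acid may add to the prenyl alkene.

In the fallback, the prenyl group is introduced after the dioxinone, so that a robust dehydrative condensation can be used. From 5 and 7, SOCl2 and cat. DMAP in DME (0 °C to rt), the conditions established for carbonyl acetals of this acid, should give the bromo benzodioxinone F8. TBSCl/imidazole gives the bis-silyl ether F9. Stille coupling of F9 with tributyl(3-methylbut-2-en-1-yl)stannane as in step 4 gives 11, where the route is rejoined.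

## Further compounds

F1 | step 8 | rac-5,7-bis[(tert-butyldimethylsilyl)oxy]-2-[7-(3-methylbut-2-en-1-yl)-1-benzofuran-5-yl]-2,3-dihydro-4H-chromen-4-one | CC(C)=CCc1cc(C2CC(=O)c3c(O[Si](C)(C)C(C)(C)C)cc(O[Si](C)(C)C(C)(C)C)cc3O2)cc2ccoc12
F2 | step 8 | (2R,4R)-5,7-bis[(tert-butyldimethylsilyl)oxy]-2-[7-(3-methylbut-2-en-1-yl)-1-benzofuran-5-yl]chroman-4-ol (2,4-cis) | CC(C)=CCc1cc([C@H]2C[C@@H](O)c3c(O[Si](C)(C)C(C)(C)C)cc(O[Si](C)(C)C(C)(C)C)cc3O2)cc2ccoc12
F3 | step 7 | 1-{2-hydroxy-4,6-bis[(tert-butyldimethylsilyl)oxy]phenyl}ethanone | CC(=O)c1c(O)cc(O[Si](C)(C)C(C)(C)C)cc1O[Si](C)(C)C(C)(C)C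
F4 | step 7 | 5-(dimethoxymethyl)-7-(3-methylbut-2-en-1-yl)-1-benzofuran | COC(OC)c1cc(CC=C(C)C)c2occc2c1
F5 | step 7 | rac-5-[chloro(methoxy)methyl]-7-(3-methylbut-2-en-1-yl)-1-benzofuran | COC(Cl)c1cc(CC=C(C)C)c2occc2c1
F6 | step 7 | rac-1-{2-[methoxy(7-(3-methylbut-2-en-1-yl)-1-benzofuran-5-yl)methoxy]-4,6-bis[(tert-butyldimethylsilyl)oxy]phenyl}ethanone | COC(Oc1cc(O[Si](C)(C)C(C)(C)C)cc(O[Si](C)(C)C(C)(C)C)c1C(C)=O)c1cc(CC=C(C)C)c2occc2c1
F7 | step 7 | trimethylsilyl enol ether of F6 (racemic) | COC(Oc1cc(O[Si](C)(C)C(C)(C)C)cc(O[Si](C)(C)C(C)(C)C)c1C(=C)O[Si](C)(C)C)c1cc(CC=C(C)C)c2occc2c1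
F8 | step 5 | rac-2-(7-bromo-1-benzofuran-5-yl)-5,7-dihydroxy-4H-1,3-benzodioxin-4-one | O=C1OC(c2cc(Br)c3occc3c2)Oc2cc(O)cc(O)c21
F9 | step 5 | rac-2-(7-bromo-1-benzofuran-5-yl)-5,7-bis[(tert-butyldimethylsilyl)oxy]-4H-1,3-benzodioxin-4-one | O=C1OC(c2cc(Br)c3occc3c2)Oc2cc(O[Si](C)(C)C(C)(C)C)cc(O[Si](C)(C)C(C)(C)C)c21
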